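**Retrosynthetic overview** (tetralin numbering of the target; ring A = dimethoxybenzo ring, ring B = saturated carbocycle, ring C = pendant catechol)
- Target 12 ⇐ hydrogenolysis of the two benzyl ethers of diol 11 ⇐ LiAlH4 reduction of the trans-fused alkoxy lactone 10, which turns the lactone carbonyl and the acetal carbon into the two CH2OH groups and releases the menthol auxiliary.
- 10 ⇐ key (3+3) annulation of the cyclopropane-fused lactone 6 with 3,4-dimethoxybenzyl bromide 7: the C4–C3 and C8a–C1 bonds of ring B form while the cyclopropane C1–C3 bond is cleaved.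
- Enabling feature: in ring B, C1 is benzylic to the electron-rich dioxygenated ring C (cation-stabilising donor) and C3 bears a carboxyl-level carbon (acceptor). This 1,3-donor–acceptor pair across C2 can be stored as a cyclopropane, and C8a of ring A, para to the C6 methoxy group, is the nucleophilic arene carbon.
- 6 ⇐ sulfonium ylide cyclopropanation of the (5R)-menthyloxybutenolide 3 with benzylic sulfonium salt 2 (from alcohol 1); the acetal stereocentre fixes C2, and C2 then controls C3 and C1.
- Ring order: lactone ring (bought in 3) → cyclopropane (step 2) → ring B (step 3, cyclopropane opened) → lactone ring opened reductively (step 4); rings A and C are bought as arenes.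

Key step: step 3

Assumption: butenolide 3 and benzyl bromide 7 are taken as purchasable; 7 is used fresh because electron-rich benzyl bromides self-condense on storage.

**Step 1**
Reactants: 1 [3,4-bis(benzyloxy)phenyl]methanol
Product: 2 1-[3,4-bis(benzyloxy)benzyl]tetrahydrothiophen-1-ium tetrafluoroborate
Conditions: tetrahydrothiophene (2 equiv), HBF4·OEt2 (1.1 equiv), CH2Cl2, 0 °C → rt; precipitate with Et2O
Reagents that add atoms: tetrahydrothiophene, C1CCSC1; tetrafluoroboric acid diethyl ether complex (counter-ion), [H+].F[B-](F)(F)F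
Why: The para-alkoxybenzylic alcohol ionises readily under HBF4 and the cation is captured by the soft sulfide (SN1 S-alkylation) to give a salt with a non-nucleophilic counter-ion; no stereocentre is involved.

**Step 2**
Reactants: 2 1-[3,4-bis(benzyloxy)benzyl]tetrahydrothiophen-1-ium tetrafluoroborate; 3 (5R)-5-(l-menthyloxy)furan-2(5H)-one
Product: 6 (1S,4R,5R,6R)-6-[3,4-bis(benzyloxy)phenyl]-4-(l-menthyloxy)-3-oxabicyclo[3.1.0]hexan-2-one, via sulfonium ylide 4 (not isolated), via enolate sulfonium betaine 5 (not isolated)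
Conditions: LiN(SiMe3)2 (1.05 equiv), THF, −78 °C; then 3, −78 → 0 °C
Reagents that add atoms: none
Why: Corey–Chaykovsky-type (Michael-initiated ring-closure) cyclopropanation, a known reaction type for 5-alkoxybutenolides: ylide 4 adds to C-4 of the butenolide on the face anti to the menthyloxy group (fixing the future C2 of the tetralin), and the enolate of betaine 5 displaces tetrahydrothiophene in a 3-exo-tet closure that should place the aryl group exo on the cis-fused bicycle.

**Step 3**
Reactants: 6 (1S,4R,5R,6R)-6-[3,4-bis(benzyloxy)phenyl]-4-(l-menthyloxy)-3-oxabicyclo[3.1.0]hexan-2-one; 7 4-(bromomethyl)-1,2-dimethoxybenzene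
Product: 10 (3R,3aR,4S,9aR)-4-[3,4-bis(benzyloxy)phenyl]-6,7-dimethoxy-3-(l-menthyloxy)-3a,4,9,9a-tetrahydronaphtho[2,3-c]furan-1(3H)-one, via iodomagnesium enolate 8 (not isolated), via benzylated benzylic iodide 9 (not isolated)
Conditions: 7 (1.3 equiv, slow addition), MgI2 (1.5 equiv), 2,6-di-tert-butyl-4-methylpyridine (1.2 equiv), THF, rt → 60 °C
Reagents that add atoms: none
Why: Proposed new method: MgI2 binds the lactone carbonyl of 6 and iodide opens the polarised bond between the aryl-bearing and the carbonyl-bearing cyclopropane carbons to give the γ-iodo magnesium enolate 8, which is C-benzylated by 7 to give 9, whose secondary para-alkoxybenzylic iodide ionises and is attacked by the dimethoxyphenyl ring para to a methoxy group, with overall loss of HBr. The closest known reaction type is the MgI2-mediated ring expansion of acyl cyclopropanes with imines or aldehydes, in which iodide opens the ring, the magnesium enolate captures a carbon electrophile and the ring closes by loss of iodide; new here are a benzylic halide as the electrophile and an arene as the closing nucleophile, which makes the sequence a (3+3) benzannulation. Ring B closes by a six-membered cationic Friedel–Crafts alkylation (arene carbon onto the benzylic cation at C1) through a chair-like transition state. C2 is carried over unchanged from 6, C3 is set by alkylation of the enolate on the face anti to the C2 substituent (trans), and C1 is set in the ring closure with the aryl group pseudo-equatorial and trans to C2; because C1 passes through a planar cation, the configuration of the iodide-bearing carbon in 8 and 9 and of C6 in 6 is immaterial. The step needs C-benzylation of the transient enolate to compete with its reclosure and protonation and needs the secondary iodide to ionise in preference to the primary halide of 7: the first is helped by the reversibility of ring opening (unreacted enolate only returns to 6) and by the hindered pyridine that holds the HBr, the second by the more stabilised secondary para-oxygenated cation and the intramolecular arene, while the regiochemistry of arylation follows from the methoxy group para to the attacking carbon.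

**Step 4**
Reactants: 10 (3R,3aR,4S,9aR)-4-[3,4-bis(benzyloxy)phenyl]-6,7-dimethoxy-3-(l-menthyloxy)-3a,4,9,9a-tetrahydronaphtho[2,3-c]furan-1(3H)-one
Product: 11 [(1S,2R,3R)-1-[3,4-bis(benzyloxy)phenyl]-6,7-dimethoxy-1,2,3,4-tetrahydronaphthalene-2,3-diyl]dimethanol
Conditions: LiAlH4 (4 equiv), THF, 0 °C → rt; H2O work-up
Reagents that add atoms: none
Why: Reduction of a γ-alkoxy-γ-lactone to a 1,4-diol: hydride reduces the lactone carbonyl and, after expulsion of menthoxide, the former acetal carbon, so both end as CH2OH; hydride addition should be faster than enolisation of the trans-fused lactone, so C2 and C3 keep their configuration.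

**Step 5**
Reactants: 11 [(1S,2R,3R)-1-[3,4-bis(benzyloxy)phenyl]-6,7-dimethoxy-1,2,3,4-tetrahydronaphthalene-2,3-diyl]dimethanol
Product: 12 4-[(1S,2R,3R)-2,3-bis(hydroxymethyl)-6,7-dimethoxy-1,2,3,4-tetrahydronaphthalen-1-yl]benzene-1,2-diol
Conditions: H2 (1 atm), Pd/C (10% Pd on carbon), degassed MeOH–EtOAc, rt
Reagents that add atoms: none
Why: Catalytic hydrogenolysis of the two benzyl aryl ethers should free the catechol without touching the methyl ethers, the primary alcohols or any stereocentre.

**Compound list**
1 | [3,4-bis(benzyloxy)phenyl]methanol | OCc1ccc(OCc2ccccc2)c(OCc2ccccc2)c1 | starting material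
2 | 1-[3,4-bis(benzyloxy)benzyl]tetrahydrothiophen-1-ium tetrafluoroborate | c1ccc(COc2ccc(C[S+]3CCCC3)cc2OCc2ccccc2)cc1.F[B-](F)(F)F | intermediate
3 | (5R)-5-{[(1R,2S,5R)-2-isopropyl-5-methylcyclohexyl]oxy}furan-2(5H)-one, i.e. (5R)-5-(l-menthyloxy)furan-2(5H)-one | O=C1C=C[C@H](O[C@@H]2C[C@H](C)CC[C@H]2C(C)C)O1 | starting material
4 | sulfonium ylide [3,4-bis(benzyloxy)phenyl](tetrahydrothiophen-1-ium-1-yl)methanide (not isolated) | [CH-](c1ccc(OCc2ccccc2)c(OCc2ccccc2)c1)[S+]1CCCC1 | intermediate
5 | enolate sulfonium betaine from conjugate addition of 4 to 3, new C-4 substituent trans to the menthyloxy group (not isolated) | [O-]C1=C[C@@H]([C@H](c2ccc(OCc3ccccc3)c(OCc3ccccc3)c2)[S+]2CCCC2)[C@H](O[C@@H]2C[C@H](C)CC[C@H]2C(C)C)O1 | intermediate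
6 | (1S,4R,5R,6R)-6-[3,4-bis(benzyloxy)phenyl]-4-(l-menthyloxy)-3-oxabicyclo[3.1.0]hexan-2-one (aryl exo, cyclopropane anti to the menthyloxy group) | O=C1O[C@@H](O[C@@H]3C[C@H](C)CC[C@H]3C(C)C)[C@@H]2[C@@H](c4ccc(OCc5ccccc5)c(OCc6ccccc6)c4)[C@H]12 | intermediate
7 | 4-(bromomethyl)-1,2-dimethoxybenzene (3,4-dimethoxybenzyl bromide) | COc1ccc(CBr)cc1OC | starting material
8 | iodomagnesium enolate of the ring-opened γ-iodo lactone, 4-[aryl(iodo)methyl] group trans to the 5-menthyloxy group (not isolated) | I[Mg]OC1=C[C@@H]([C@H](c2ccc(OCc3ccccc3)c(OCc3ccccc3)c2)I)[C@H](O[C@@H]2C[C@H](C)CC[C@H]2C(C)C)O1 | intermediate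
9 | (5R)-4-{[3,4-bis(benzyloxy)phenyl](iodo)methyl}-3-(3,4-dimethoxybenzyl)-5-(l-menthyloxy)dihydrofuran-2(3H)-one, 3,4-trans and 4,5-trans (not isolated) | O=C1O[C@@H](O[C@@H]2C[C@H](C)CC[C@H]2C(C)C)[C@H]([C@H](c2ccc(OCc3ccccc3)c(OCc3ccccc3)c2)I)[C@H]1Cc1ccc(OC)c(OC)c1 | intermediate
10 | (3R,3aR,4S,9aR)-4-[3,4-bis(benzyloxy)phenyl]-6,7-dimethoxy-3-(l-menthyloxy)-3a,4,9,9a-tetrahydronaphtho[2,3-c]furan-1(3H)-one (trans-fused lactone, aryl trans to the acetal carbon) | COc1cc2c(cc1OC)[C@H](c1ccc(OCc3ccccc3)c(OCc3ccccc3)c1)[C@H]1[C@H](O[C@@H]3C[C@H](C)CC[C@H]3C(C)C)OC(=O)[C@@H]1C2 | intermediate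
11 | [(1S,2R,3R)-1-[3,4-bis(benzyloxy)phenyl]-6,7-dimethoxy-1,2,3,4-tetrahydronaphthalene-2,3-diyl]dimethanol | COc1cc2c(cc1OC)[C@H](c1ccc(OCc3ccccc3)c(OCc3ccccc3)c1)[C@@H](CO)[C@H](CO)C2 | intermediate
12 | 4-[(1S,2R,3R)-2,3-bis(hydroxymethyl)-6,7-dimethoxy-1,2,3,4-tetrahydronaphthalen-1-yl]benzene-1,2-diol | COc1cc2c(cc1OC)[C@H](c1ccc(O)c(O)c1)[C@@H](CO)[C@H](CO)C2 | target

**Totals**
Total step count: 5. Longest linear sequence: 5 steps (1 → 2 → 6 → 10 → 11 → 12).

**Steps most likely to fail**

1. Step 3 (proposed new method). What may go wrong: the ring-opened enolate is reprotonated or recloses faster than it is C-benzylated, the benzyl bromide self-condenses under the Lewis acid, or the arene of 7 opens the cyclopropane first and erodes control at C1. The fallback uses known chemistry, sets out from 3 and comes back at 11. 2-(3,4-Dimethoxyphenyl)-1,3-dithiane F1 (from 3,4-dimethoxybenzaldehyde and propane-1,3-dithiol, BF3·OEt2) is lithiated (n-BuLi, THF, −78 °C) and added to 3 anti to the menthyloxy group. The lactone enolate is trapped in the same flask by purchased 3,4-bis(benzyloxy)benzaldehyde anti to the new substituent (tandem conjugate addition–aldol) to give the trans,trans hydroxybenzyl lactone F2. CF3CO2H in CH2Cl2 ionises the carbinol and closes ring B by Friedel–Crafts alkylation to give the spiro-dithiane tetralin lactone F3. Raney Ni in acetone removes the dithiane to give the regioisomeric trans-fused lactone F4 (carbonyl on C2, acetal carbon on C3), and LiAlH4 as in step 4 reduces F4 to 11.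

2. Step 2. What may go wrong: the electron-rich sulfonium ylide decomposes (rearrangement or loss of the sulfide), or the butenolide is deprotonated at its acetal carbon instead of undergoing conjugate addition. The fallback sets out from 3 and comes back at 6. Purchased 3,4-bis(benzyloxy)benzaldehyde and TsNHNH2 give the tosylhydrazone F5. Its sodium salt (NaOMe) is warmed in the presence of 3, so that the aryldiazomethane F6 forms in the flask (Bamford–Stevens) and adds across the butenolide double bond anti to the menthyloxy group, carbon to C-4, to give the cis-fused 1-pyrazoline F7. Irradiation (or gentle heating) extrudes N2 and closes the cyclopropane to 6.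

3. Step 4. What may go wrong: enolisation and epimerisation of the strained trans-fused lactone under the basic hydride conditions before reduction is complete, eroding the 2,3-trans relationship. The fallback sets out from 10 and comes back at 11. NaBH4 in aqueous ethanolic KOH first opens the alkoxy lactone to the aldehyde carboxylate, in which all three substituents of ring B are equatorial so that any equilibration reinforces the wanted configuration, and reduces the aldehyde; acidification gives the hydroxy acid F8. BH3·THF then reduces the carboxylic acid to give 11.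

**Further compounds**
F1 | step 3 | 2-(3,4-dimethoxyphenyl)-1,3-dithiane | COc1ccc(C2SCCCS2)cc1OC
F2 | step 3 | (5R)-4-[2-(3,4-dimethoxyphenyl)-1,3-dithian-2-yl]-3-{[3,4-bis(benzyloxy)phenyl](hydroxy)methyl}-5-(l-menthyloxy)dihydrofuran-2(3H)-one, 3,4-trans and 4,5-trans, carbinol carbon as a mixture | O=C1O[C@@H](O[C@@H]2C[C@H](C)CC[C@H]2C(C)C)[C@H](C2(SCCCS2)c2ccc(OC)c(OC)c2)[C@H]1C(O)c1ccc(OCc2ccccc2)c(OCc2ccccc2)c1
F3 | step 3 | spiro-dithiane tetralin lactone: trans-fused 9-[3,4-bis(benzyloxy)phenyl]-6,7-dimethoxy-3-(l-menthyloxy)-3a,9,9a-trihydronaphtho[2,3-c]furan-1(3H)-one with a 1,3-dithiane spiro at C4 | COc1cc2c(cc1OC)[C@H](c1ccc(OCc3ccccc3)c(OCc3ccccc3)c1)[C@H]1C(=O)O[C@@H](O[C@@H]3C[C@H](C)CC[C@H]3C(C)C)[C@@H]1C23SCCCS3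
F4 | step 3 | regioisomeric trans-fused lactone: 9-[3,4-bis(benzyloxy)phenyl]-6,7-dimethoxy-3-(l-menthyloxy)-3a,4,9,9a-tetrahydronaphtho[2,3-c]furan-1(3H)-one | COc1cc2c(cc1OC)[C@H](c1ccc(OCc3ccccc3)c(OCc3ccccc3)c1)[C@H]1C(=O)O[C@@H](O[C@@H]3C[C@H](C)CC[C@H]3C(C)C)[C@@H]1C2
F5 | step 2 | 3,4-bis(benzyloxy)benzaldehyde (E)-tosylhydrazone | Cc1ccc(cc1)S(=O)(=O)N/N=C/c1ccc(OCc2ccccc2)c(OCc2ccccc2)c1
F6 | step 2 | [3,4-bis(benzyloxy)phenyl]diazomethane | [N-]=[N+]=Cc1ccc(OCc2ccccc2)c(OCc2ccccc2)c1
F7 | step 2 | cis-fused 1-pyrazoline: 3-[3,4-bis(benzyloxy)phenyl]-4-(l-menthyloxy)-3,3a,4,6a-tetrahydro-6H-furo[3,4-c]pyrazol-6-one, ring fusion anti to the menthyloxy group | O=C1O[C@@H](O[C@@H]3C[C@H](C)CC[C@H]3C(C)C)[C@@H]2[C@@H](c4ccc(OCc5ccccc5)c(OCc6ccccc6)c4)N=N[C@H]12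
F8 | step 4 | (2R,3R,4S)-4-[3,4-bis(benzyloxy)phenyl]-3-(hydroxymethyl)-6,7-dimethoxy-1,2,3,4-tetrahydronaphthalene-2-carboxylic acid | COc1cc2c(cc1OC)[C@H](c1ccc(OCc3ccccc3)c(OCc3ccccc3)c1)[C@@H](CO)[C@H](C(=O)O)C2
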